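**Retrosynthetic overview**

1. Numbering used throughout: δ-lactone ring C1(H2)–O2–C3(=O)–C4–C4a–C11a; nine-membered ring C4a–C5–C6–C7(OH)(Me)–C8–C9–C10–C11–C11a; C19 is the exocyclic CH2 on C11; C12–C15 is the side chain.
2. Endgame: the C8–C9 epoxide comes from hydroxyl-directed epoxidation of a Z-C8=C9 olefin by the C7 carbinol; C4=C12 comes from Horner–Wadsworth–Emmons coupling of a C4 phosphonate with a prenol-derived epoxy aldehyde (C12–C15).
3. Nine-membered ring (formed second): ring-closing metathesis at C8=C9 after allylation of a C11 aldehyde; C11=C19 from the C11 ketone.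
4. δ-Lactone ring (formed first, key step): C4–C4a and C1–C11a are made in one amine-catalysed Michael/α-alkylation domino between a linalool-derived enal (C5–C11, with C7 from the chiral pool) and chloromethyl 2-(diethoxyphosphoryl)acetate (C1–O2–C3–C4).
5. Enabling feature: C11, the ring carbon that carries the exocyclic methylene, is bonded to ring-fusion carbon C11a. At the aldehyde level it makes C4a and C11a the β- and α-carbons of an enal, while C4 is α to the lactone carbonyl C3 and C1 is an O-bound CH2, so the lactone ring maps onto iminium (C4 to C4a) then enamine (C11a to C1) reactivity.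

Key step: step 5

Remark: (S)-(+)-linalool (coriandrol) is taken as the commercial chiral-pool source of C7; epimers at the phosphonate-bearing C4 and at the transient C11 carbinol are carried as mixtures because both centres are destroyed later.

**Route**

Step 1
Reactants: 1 (S)-(+)-linalool [(3S)-3,7-dimethylocta-1,6-dien-3-ol]
Product: 2 (3S)-3,7-dimethyl-3-(triethylsilyloxy)octa-1,6-diene
Conditions: Et3SiOTf, 2,6-lutidine, CH2Cl2, −78 to 0 °C
Reagents that add atoms: triethylsilyl trifluoromethanesulfonate, CC[Si](CC)(CC)OS(=O)(=O)C(F)(F)F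
Why: Silylation of the tertiary alcohol with the silyl triflate and a hindered pyridine base is a standard protection that leaves the carbinol stereocentre (the later C7) untouched and keeps this oxygen out of the iminium chemistry of step 5.

Step 2
Reactants: 2 (3S)-3,7-dimethyl-3-(triethylsilyloxy)octa-1,6-diene
Product: 3 (4S)-4-methyl-4-(triethylsilyloxy)hex-5-enal
Conditions: O3 (1 equiv, Sudan Red 7B as end-point indicator), CH2Cl2, −78 °C; then Me2S, −78 °C to rt
Reagents that add atoms: ozone, [O-][O+]=O
Why: Chemoselective ozonolysis with reductive work-up cleaves the electron-rich trisubstituted olefin far faster than the vinyl group, which is deactivated by the allylic oxygen and shielded by the quaternary centre, so the aldehyde carbon that becomes C4a is unmasked.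

Step 3
Reactants: 3 (4S)-4-methyl-4-(triethylsilyloxy)hex-5-enal
Product: 4 (2E,6S)-6-methyl-6-(triethylsilyloxy)octa-2,7-dienal
Conditions: Ph3P=CHCHO, toluene, 80 °C
Reagents that add atoms: (triphenylphosphoranylidene)acetaldehyde, O=CC=P(c1ccccc1)(c1ccccc1)c1ccccc1
Why: Wittig olefination with the stabilised formyl ylide gives the two-carbon-homologated E-enal under neutral conditions.

Step 4
Reactants: 5 2-(diethoxyphosphoryl)acetic acid
Product: 6 chloromethyl 2-(diethoxyphosphoryl)acetate
Conditions: ClCH2OSO2Cl, NaHCO3, Bu4NHSO4 (10 mol %), CH2Cl2/H2O, 0 °C to rt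
Reagents that add atoms: chloromethyl chlorosulfate, ClCOS(=O)(=O)Cl
Why: O-Alkylation of the carboxylate by chloromethyl chlorosulfate under phase-transfer conditions is the standard route to chloromethyl esters, the chlorosulfate being displaced far faster than the chloride.

Step 5
Reactants: 4 (2E,6S)-6-methyl-6-(triethylsilyloxy)octa-2,7-dienal; 6 chloromethyl 2-(diethoxyphosphoryl)acetate
Product: 8 diethyl [(4S,5S)-5-formyl-4-[(3S)-3-methyl-3-(triethylsilyloxy)pent-4-en-1-yl]-2-oxooxan-3-yl]phosphonate (epimers at the phosphonate carbon), via Michael-adduct enamine 7 (not isolated)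
Conditions: (R)-α,α-diphenylprolinol trimethylsilyl ether (20 mol %), 2,6-lutidine (1.5 equiv), Bu4NI (10 mol %), CH2Cl2, 0 °C to rt
Reagents that add atoms: none
Why: Proposed new method: the secondary amine condenses with enal 4 to the E-iminium ion, the C–H acidic carbon of 6 (the later C4) adds to the β-carbon (C4a), and the enamine 7 so formed is alkylated at its α-carbon (C11a) by the tethered acyloxymethyl halide carbon (C1), after which hydrolysis returns the catalyst and the aldehyde. The closest known reaction type is the aminocatalytic iminium–enamine Michael/α-alkylation domino of enals with halogenated malonates and β-keto esters that gives cyclopropanes and cyclopentanes; a halomethyl ester as the tethered electrophile, which makes the new ring a δ-lactone, and a phosphonoacetate as the donor are the untested parts. The lactone ring closes by 6-exo-tet attack of the enamine carbon on CH2–X, and this is the only closure open to 7, because every other pairing of its nucleophilic and electrophilic carbons would give a four-membered ring. C4a is set by the catalyst, whose CPh2(OSiMe3) group shields one face of the s-trans E-iminium so that the (R)-amine should give 4aS; C11a is set relative to C4a as the trans (diequatorial) isomer in the chair-like closure and stays under thermodynamic control because the α-formyl centre epimerises through the enamine; C4 is left as a mixture that converges in step 14. The step needs 1,4- over 1,2-addition (no Horner–Wadsworth–Emmons olefination of the enal) and C- over N-alkylation, which iminium activation, the absence of metal cations and strong base, and the hindered catalyst nitrogen are expected to secure, while the silyl ether at C7 blocks oxa-Michael closure.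

Step 6
Reactants: 8 diethyl [(4S,5S)-5-formyl-4-[(3S)-3-methyl-3-(triethylsilyloxy)pent-4-en-1-yl]-2-oxooxan-3-yl]phosphonate
Product: 9 diethyl [(4S,5S)-5-(1-hydroxybut-3-en-1-yl)-4-[(3S)-3-methyl-3-(triethylsilyloxy)pent-4-en-1-yl]-2-oxooxan-3-yl]phosphonate (carbinol epimers)
Conditions: allylB(pin), CH2Cl2, rt; aqueous work-up (8 is used directly after filtration)
Reagents that add atoms: allylboronic acid pinacol ester, C=CCB1OC(C)(C)C(C)(C)O1
Why: Uncatalysed allylboration through a closed six-membered transition state is selective for the aldehyde over lactone and phosphonate and is non-basic, so C11a is not epimerised and the lactone oxygen is not eliminated, while the new C11 carbinol centre may form as a mixture because it is oxidised in step 7.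

Step 7
Reactants: 9 diethyl [(4S,5S)-5-(1-hydroxybut-3-en-1-yl)-4-[(3S)-3-methyl-3-(triethylsilyloxy)pent-4-en-1-yl]-2-oxooxan-3-yl]phosphonate
Product: 10 diethyl [(4S,5S)-5-(but-3-enoyl)-4-[(3S)-3-methyl-3-(triethylsilyloxy)pent-4-en-1-yl]-2-oxooxan-3-yl]phosphonate
Conditions: Dess–Martin periodinane, CH2Cl2, 0 °C to rt
Reagents that add atoms: none
Why: Dess–Martin oxidation converts both carbinol epimers into the single β,γ-unsaturated ketone under near-neutral conditions that do not move the double bond into conjugation.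

Step 8
Reactants: 10 diethyl [(4S,5S)-5-(but-3-enoyl)-4-[(3S)-3-methyl-3-(triethylsilyloxy)pent-4-en-1-yl]-2-oxooxan-3-yl]phosphonate
Product: 11 diethyl [(4aS,7S,8Z,11aS)-7-methyl-3,11-dioxo-7-(triethylsilyloxy)-1,3,4,4a,5,6,7,10,11,11a-decahydrocyclonona[c]pyran-4-yl]phosphonate
Conditions: second-generation Grubbs catalyst RuCl2(=CHPh)(PCy3)(H2IMes) (10 mol %), 1,4-benzoquinone (20 mol %), CH2Cl2 (1 mM), 40 °C
Reagents that add atoms: none
Why: Ring-closing olefin metathesis joins the allyl and vinyl termini with loss of ethylene, the trans-diequatorial arms on the lactone chair holding the two olefins close and the nine-membered ring accepting only the Z-olefin, while benzoquinone suppresses ruthenium-hydride double-bond migration.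

Step 9
Reactants: 11 diethyl [(4aS,7S,8Z,11aS)-7-methyl-3,11-dioxo-7-(triethylsilyloxy)-1,3,4,4a,5,6,7,10,11,11a-decahydrocyclonona[c]pyran-4-yl]phosphonate
Product: 12 diethyl [(4aS,7S,8Z,11aR)-7-methyl-11-methylidene-3-oxo-7-(triethylsilyloxy)-1,3,4,4a,5,6,7,10,11,11a-decahydrocyclonona[c]pyran-4-yl]phosphonate
Conditions: Zn, CH2Br2, TiCl4 (pre-formed Lombardo reagent), THF/CH2Cl2, 0 °C to rt
Reagents that add atoms: dibromomethane, BrCBr
Why: Lombardo methylenation uses a non-basic geminal dimetallic methylene reagent that converts easily enolised ketones without epimerising C11a, without β-elimination of the lactone oxygen and without touching lactone or phosphonate.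

Step 10
Reactants: 13 3-methylbut-2-en-1-ol (prenol)
Product: 14 [(2S)-3,3-dimethyloxiran-2-yl]methanol
Conditions: Ti(OiPr)4 (10 mol %), L-(+)-diethyl tartrate (12 mol %), t-BuOOH, 4 Å MS, CH2Cl2, −20 °C
Reagents that add atoms: tert-butyl hydroperoxide, CC(C)(C)OO
Why: Sharpless asymmetric epoxidation of the primary allylic alcohol with the L-(+)-tartrate ligand delivers oxygen to the face that gives the 2S epoxide, which becomes C14.

Step 11
Reactants: 14 [(2S)-3,3-dimethyloxiran-2-yl]methanol
Product: 16 (1S)-1-[(2S)-3,3-dimethyloxiran-2-yl]prop-2-en-1-ol, via (2R)-3,3-dimethyloxirane-2-carbaldehyde 15 (not isolated)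
Conditions: (COCl)2, DMSO, THF, −78 °C; Et3N; then CH2=CHMgBr, −78 to 0 °C
Reagents that add atoms: vinylmagnesium bromide, C=C[Mg]Br
Why: Swern oxidation followed by Grignard addition in the same flask avoids isolating the volatile epoxy aldehyde, and Felkin–Anh addition anti to the epoxide C–O bond should favour the erythro carbinol at the later C13, the minor epimer being removed by chromatography.

Step 12
Reactants: 16 (1S)-1-[(2S)-3,3-dimethyloxiran-2-yl]prop-2-en-1-ol
Product: 17 (2S)-3,3-dimethyl-2-[(1S)-1-(triethylsilyloxy)prop-2-en-1-yl]oxirane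
Conditions: Et3SiCl, imidazole, CH2Cl2, 0 °C to rt
Reagents that add atoms: chlorotriethylsilane, CC[Si](Cl)(CC)CC
Why: Silylation of the secondary alcohol with the silyl chloride and imidazole is a standard protection that does not affect the epoxide.

Step 13
Reactants: 17 (2S)-3,3-dimethyl-2-[(1S)-1-(triethylsilyloxy)prop-2-en-1-yl]oxirane
Product: 18 (2R)-2-[(2S)-3,3-dimethyloxiran-2-yl]-2-(triethylsilyloxy)acetaldehyde
Conditions: O3, CH2Cl2, −78 °C; then Me2S, −78 °C to rt
Reagents that add atoms: ozone, [O-][O+]=O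
Why: Ozonolysis of the terminal vinyl group with reductive work-up gives the α-silyloxy aldehyde without touching epoxide or silyl ether, and the aldehyde is used at once to avoid epimerisation.

Step 14
Reactants: 12 diethyl [(4aS,7S,8Z,11aR)-7-methyl-11-methylidene-3-oxo-7-(triethylsilyloxy)-1,3,4,4a,5,6,7,10,11,11a-decahydrocyclonona[c]pyran-4-yl]phosphonate; 18 (2R)-2-[(2S)-3,3-dimethyloxiran-2-yl]-2-(triethylsilyloxy)acetaldehyde
Product: 19 (4E,4aS,7S,8Z,11aR)-4-[(2S)-2-[(2S)-3,3-dimethyloxiran-2-yl]-2-(triethylsilyloxy)ethylidene]-7-methyl-11-methylidene-7-(triethylsilyloxy)-4,4a,5,6,7,10,11,11a-octahydrocyclonona[c]pyran-3(1H)-one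
Conditions: LiCl, DBU, MeCN, 0 °C to rt
Reagents that add atoms: none
Why: Horner–Wadsworth–Emmons olefination under Masamune–Roush conditions converges both phosphonate epimers through one stabilised anion and should favour the E-alkylidene lactone with the side chain anti to the carbonyl, the mild base sparing the α-silyloxy aldehyde stereocentre.

Step 15
Reactants: 19 (4E,4aS,7S,8Z,11aR)-4-[(2S)-2-[(2S)-3,3-dimethyloxiran-2-yl]-2-(triethylsilyloxy)ethylidene]-7-methyl-11-methylidene-7-(triethylsilyloxy)-4,4a,5,6,7,10,11,11a-octahydrocyclonona[c]pyran-3(1H)-one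
Product: 20 (4E,4aS,7S,8Z,11aR)-4-[(2S)-2-[(2S)-3,3-dimethyloxiran-2-yl]-2-hydroxyethylidene]-7-hydroxy-7-methyl-11-methylidene-4,4a,5,6,7,10,11,11a-octahydrocyclonona[c]pyran-3(1H)-one
Conditions: Bu4NF, AcOH (1:1), THF, 0 °C to rt
Reagents that add atoms: none
Why: Acetic-acid-buffered fluoride cleaves both triethylsilyl ethers while the near-neutral medium leaves the epoxide, the lactone and the skipped diene intact.

Step 16
Reactants: 20 (4E,4aS,7S,8Z,11aR)-4-[(2S)-2-[(2S)-3,3-dimethyloxiran-2-yl]-2-hydroxyethylidene]-7-hydroxy-7-methyl-11-methylidene-4,4a,5,6,7,10,11,11a-octahydrocyclonona[c]pyran-3(1H)-one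
Product: 21 CNP0147265.1, the (4E,4aS,7S,8R,9R,11aR)-8,9-epoxide of 20
Conditions: VO(acac)2 (10 mol %), t-BuOOH, CH2Cl2, 0 °C to rt
Reagents that add atoms: tert-butyl hydroperoxide, CC(C)(C)OO
Why: Hydroxyl-directed vanadium-catalysed epoxidation delivers oxygen from the metal-bound tertiary allylic C7 alkoxide to the adjacent Z-olefin on the face of the hydroxyl group, the sense established for medium-ring cycloalkenols, which sets 8R,9R, while the exocyclic methylene has no directing group and the C4=C12 olefin is electron-poor.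

**Compound list**

1 | (S)-(+)-linalool [(3S)-3,7-dimethylocta-1,6-dien-3-ol] | C=C[C@@](C)(O)CCC=C(C)C | starting material
2 | (3S)-3,7-dimethyl-3-(triethylsilyloxy)octa-1,6-diene | C=C[C@@](C)(O[Si](CC)(CC)CC)CCC=C(C)C | intermediate
3 | (4S)-4-methyl-4-(triethylsilyloxy)hex-5-enal | C=C[C@@](C)(O[Si](CC)(CC)CC)CCC=O | intermediate
4 | (2E,6S)-6-methyl-6-(triethylsilyloxy)octa-2,7-dienal | C=C[C@@](C)(O[Si](CC)(CC)CC)CC/C=C/C=O | intermediate
5 | 2-(diethoxyphosphoryl)acetic acid | CCOP(=O)(CC(=O)O)OCC | starting material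
6 | chloromethyl 2-(diethoxyphosphoryl)acetate | CCOP(=O)(CC(=O)OCCl)OCC | intermediate
7 | Michael-adduct enamine (E-enamine of the catalyst at C11, chloromethyl ester intact) | C=C[C@@](C)(O[Si](CC)(CC)CC)CC[C@@H](/C=C/N1CCC[C@@H]1C(O[Si](C)(C)C)(c1ccccc1)c1ccccc1)C(P(=O)(OCC)OCC)C(=O)OCCl | intermediate
8 | diethyl [(4S,5S)-5-formyl-4-[(3S)-3-methyl-3-(triethylsilyloxy)pent-4-en-1-yl]-2-oxooxan-3-yl]phosphonate (epimers at the phosphonate carbon) | C=C[C@@](C)(O[Si](CC)(CC)CC)CC[C@@H]1C(P(=O)(OCC)OCC)C(=O)OC[C@H]1C=O | intermediate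
9 | diethyl [(4S,5S)-5-(1-hydroxybut-3-en-1-yl)-4-[(3S)-3-methyl-3-(triethylsilyloxy)pent-4-en-1-yl]-2-oxooxan-3-yl]phosphonate (carbinol epimers) | C=C[C@@](C)(O[Si](CC)(CC)CC)CC[C@@H]1C(P(=O)(OCC)OCC)C(=O)OC[C@H]1C(O)CC=C | intermediate
10 | diethyl [(4S,5S)-5-(but-3-enoyl)-4-[(3S)-3-methyl-3-(triethylsilyloxy)pent-4-en-1-yl]-2-oxooxan-3-yl]phosphonate | C=C[C@@](C)(O[Si](CC)(CC)CC)CC[C@@H]1C(P(=O)(OCC)OCC)C(=O)OC[C@H]1C(=O)CC=C | intermediate
11 | diethyl [(4aS,7S,8Z,11aS)-7-methyl-3,11-dioxo-7-(triethylsilyloxy)-1,3,4,4a,5,6,7,10,11,11a-decahydrocyclonona[c]pyran-4-yl]phosphonate | O=C1C/C=C\[C@@](C)(O[Si](CC)(CC)CC)CC[C@@H]2C(P(=O)(OCC)OCC)C(=O)OC[C@@H]12 | intermediate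
12 | diethyl [(4aS,7S,8Z,11aR)-7-methyl-11-methylidene-3-oxo-7-(triethylsilyloxy)-1,3,4,4a,5,6,7,10,11,11a-decahydrocyclonona[c]pyran-4-yl]phosphonate | C=C1C/C=C\[C@@](C)(O[Si](CC)(CC)CC)CC[C@@H]2C(P(=O)(OCC)OCC)C(=O)OC[C@@H]12 | intermediate
13 | 3-methylbut-2-en-1-ol (prenol) | CC(C)=CCO | starting material
14 | [(2S)-3,3-dimethyloxiran-2-yl]methanol | OC[C@@H]1OC1(C)C | intermediate
15 | (2R)-3,3-dimethyloxirane-2-carbaldehyde | O=C[C@@H]1OC1(C)C | intermediate
16 | (1S)-1-[(2S)-3,3-dimethyloxiran-2-yl]prop-2-en-1-ol | C=C[C@H](O)[C@@H]1OC1(C)C | intermediate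
17 | (2S)-3,3-dimethyl-2-[(1S)-1-(triethylsilyloxy)prop-2-en-1-yl]oxirane | C=C[C@H](O[Si](CC)(CC)CC)[C@@H]1OC1(C)C | intermediate
18 | (2R)-2-[(2S)-3,3-dimethyloxiran-2-yl]-2-(triethylsilyloxy)acetaldehyde | O=C[C@H](O[Si](CC)(CC)CC)[C@@H]1OC1(C)C | intermediate
19 | (4E,4aS,7S,8Z,11aR)-4-[(2S)-2-[(2S)-3,3-dimethyloxiran-2-yl]-2-(triethylsilyloxy)ethylidene]-7-methyl-11-methylidene-7-(triethylsilyloxy)-4,4a,5,6,7,10,11,11a-octahydrocyclonona[c]pyran-3(1H)-one | C=C1C/C=C\[C@@](C)(O[Si](CC)(CC)CC)CC[C@@H]2/C(=C\[C@H](O[Si](CC)(CC)CC)[C@@H]3OC3(C)C)C(=O)OC[C@@H]12 | intermediate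
20 | (4E,4aS,7S,8Z,11aR)-4-[(2S)-2-[(2S)-3,3-dimethyloxiran-2-yl]-2-hydroxyethylidene]-7-hydroxy-7-methyl-11-methylidene-4,4a,5,6,7,10,11,11a-octahydrocyclonona[c]pyran-3(1H)-one | C=C1C/C=C\[C@@](C)(O)CC[C@@H]2/C(=C\[C@H](O)[C@@H]3OC3(C)C)C(=O)OC[C@@H]12 | intermediate
21 | CNP0147265.1, the (4E,4aS,7S,8R,9R,11aR)-8,9-epoxide of 20 | C=C1C[C@H]2O[C@H]2[C@@](C)(O)CC[C@@H]2/C(=C\[C@H](O)[C@@H]3OC3(C)C)C(=O)OC[C@@H]12 | target

**Step count and risks**

Total step count: 16. Longest linear sequence: 11 steps (steps 1, 2, 3, 5, 6, 7, 8, 9, 14, 15, 16).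

The three steps most likely to fail:

1. Step 5 (proposed new method). What may go wrong:
   - conjugate addition of the weakly C–H acidic phosphonoacetate may be slow, leaving room for 1,2-addition and olefination of the enal;
   - the catalyst nitrogen may be alkylated by the halomethyl ester;
   - the six-membered closure may be slow because the ester must reach its s-trans rotamer;
   - the amine may trigger β-elimination of the lactone oxygen from the product.

   Fallback, known reaction types only, setting out from 3 and coming back at 8: Knoevenagel condensation of 3 with triethyl phosphonoacetate (piperidine, AcOH, benzene, reflux with water removal) should give ethyl (6S)-2-(diethoxyphosphoryl)-6-methyl-6-(triethylsilyloxy)octa-2,7-dienoate F1. An enamine-catalysed Michael addition of 3-[(4-methoxybenzyl)oxy]propanal to F1 under (R)-α,α-diphenylprolinol trimethylsilyl ether, the reaction type established for aldehydes with alkylidene malonates and vinyl phosphonates, then forms the C4a–C11a bond and should give ethyl (3S,6S)-2-(diethoxyphosphoryl)-3-{1-[(4-methoxybenzyl)oxy]-3-oxopropan-2-yl}-6-methyl-6-(triethylsilyloxy)oct-7-enoate F2. DDQ (CH2Cl2, pH 7 buffer) frees the primary alcohol to give ethyl (3S,6S)-2-(diethoxyphosphoryl)-3-(1-hydroxy-3-oxopropan-2-yl)-6-methyl-6-(triethylsilyloxy)oct-7-enoate F3, and PPTS in warm benzene closes the δ-lactone onto the ethyl ester, the formyl-bearing centre settling trans, to give 8.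

2. Step 8. What may go wrong: intermolecular metathesis (oligomerisation) may outpace closure of the strained nine-membered ring, and the allyl ketone may isomerise into conjugation before it cyclises.

   Fallback, setting out from 9 and coming back at 11, replacing olefin metathesis by reductive carbonyl coupling: ozonolysis of both terminal olefins of 9 (O3, CH2Cl2, −78 °C; Me2S) should give diethyl [(4S,5S)-5-(1-hydroxy-3-oxopropyl)-4-[(3S)-3-methyl-4-oxo-3-(triethylsilyloxy)butyl]-2-oxooxan-3-yl]phosphonate F4. McMurry coupling of the two aldehydes (TiCl3(DME)1.5, Zn–Cu couple, DME, reflux, slow addition), a reaction that is little affected by ring size, should give diethyl [(4aS,7S,8Z,11aS)-11-hydroxy-7-methyl-3-oxo-7-(triethylsilyloxy)-1,3,4,4a,5,6,7,10,11,11a-decahydrocyclonona[c]pyran-4-yl]phosphonate F5. Dess–Martin oxidation of F5 gives 11.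

3. Step 14. What may go wrong: E/Z selectivity may erode with the α-branched cyclic phosphonate, and the α-silyloxy aldehyde may epimerise or decompose under base.

   Fallback, setting out from 12 and coming back at 19, replacing the olefination by cross-metathesis: Horner–Wadsworth–Emmons reaction of 12 with aqueous formaldehyde (K2CO3, THF/H2O) should give (4aS,7S,8Z,11aR)-7-methyl-4,11-dimethylidene-7-(triethylsilyloxy)-4,4a,5,6,7,10,11,11a-octahydrocyclonona[c]pyran-3(1H)-one F6. Cross-metathesis of F6 with an excess of 17 under second-generation Hoveyda–Grubbs catalyst RuCl2(=CH-C6H4-2-OiPr)(H2IMes) in CH2Cl2 at 40 °C should give 19, the E-trisubstituted olefin being the thermodynamic cross-metathesis product.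

**Further compounds**

F1 | step 5 | ethyl (6S)-2-(diethoxyphosphoryl)-6-methyl-6-(triethylsilyloxy)octa-2,7-dienoate (E/Z mixture) | C=C[C@@](C)(O[Si](CC)(CC)CC)CCC=C(C(=O)OCC)P(=O)(OCC)OCC
F2 | step 5 | ethyl (3S,6S)-2-(diethoxyphosphoryl)-3-{1-[(4-methoxybenzyl)oxy]-3-oxopropan-2-yl}-6-methyl-6-(triethylsilyloxy)oct-7-enoate | C=C[C@@](C)(O[Si](CC)(CC)CC)CC[C@@H](C(C=O)COCc1ccc(OC)cc1)C(P(=O)(OCC)OCC)C(=O)OCC
F3 | step 5 | ethyl (3S,6S)-2-(diethoxyphosphoryl)-3-(1-hydroxy-3-oxopropan-2-yl)-6-methyl-6-(triethylsilyloxy)oct-7-enoate | C=C[C@@](C)(O[Si](CC)(CC)CC)CC[C@@H](C(C=O)CO)C(P(=O)(OCC)OCC)C(=O)OCC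
F4 | step 8 | diethyl [(4S,5S)-5-(1-hydroxy-3-oxopropyl)-4-[(3S)-3-methyl-4-oxo-3-(triethylsilyloxy)butyl]-2-oxooxan-3-yl]phosphonate | O=C[C@@](C)(O[Si](CC)(CC)CC)CC[C@@H]1C(P(=O)(OCC)OCC)C(=O)OC[C@H]1C(O)CC=O
F5 | step 8 | diethyl [(4aS,7S,8Z,11aS)-11-hydroxy-7-methyl-3-oxo-7-(triethylsilyloxy)-1,3,4,4a,5,6,7,10,11,11a-decahydrocyclonona[c]pyran-4-yl]phosphonate | OC1C/C=C\[C@@](C)(O[Si](CC)(CC)CC)CC[C@@H]2C(P(=O)(OCC)OCC)C(=O)OC[C@@H]12
F6 | step 14 | (4aS,7S,8Z,11aR)-7-methyl-4,11-dimethylidene-7-(triethylsilyloxy)-4,4a,5,6,7,10,11,11a-octahydrocyclonona[c]pyran-3(1H)-one | C=C1C/C=C\[C@@](C)(O[Si](CC)(CC)CC)CC[C@@H]2C(=C)C(=O)OC[C@@H]12
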